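The runs stem from a simulated flask with made-up constants.

By 0.667 min the red run held 1 % of its substrate. I took that fast step as over and reckoned with what it left free: 94.0 % of the charge, in neither product.

- red: substrate 0.38 M; solid reagent 0.50 M; run made earlier
- flask: substrate 0.25 M; solid reagent 0.500 M; time 50 min

- red (time / min: target / %, side product / %, substrate / %): 0.667: 3, 2, 1; 2.00: 4, 25, 0; 3.00: 6, 41, 0; 5.00: 11, 63, 0

(standard deviation of a reading: 1.5 percentage points)

- solid reagent is a solid; its amount is given per volume of the solution
- at the start none of the solid reagent is in solution

* ratio of target to side product at 20 s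
* ratio of target to side product at 50 min
* which of target and side product there is more of at 50 min

I read target over side product twice, from different readings of the red run. At 2.00 min it stood at 0.160, and at 5.00 min at 0.175, while side product went from 25 % to 63 %. The gap of 0.0146 is smaller than the 0.0238 by which the scatter of one target reading moves the later ratio. So these readings could not tell the two ratios apart; that shows no constancy, and I simply assumed one number for both. Pooled from 2.00 min on, the readings gave 0.163. I carried this as the split, target per side product in fractions of the charge, a selectivity factor.

The flask has 0.25 M of substrate against 0.38 M in the red run, on 0.500 M of solid reagent. I assumed the split held per charge, so I expected 0.163 at 50 min, with side product ahead. At 0.667 min the products stood at 3 % and 2 % against a scatter of 1.5 percentage points, so I committed to no early ratio.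

The forecast gave 1.5 (0.5 to 5) at 20 s, 10 (2 to 35) at 50 min, and target ahead. Its ground was this: “This suggests side product slowly converts to target.” My split lies below that range.

The flask gave 0.715 at 20 s and 0.167 at 50 min, with side product ahead.

    substrate → intermediate A (k = 0.170 s⁻¹)
    partner + intermediate A → target (k = 0.0780 L mol⁻¹ s⁻¹)
    intermediate A ⇌ intermediate B (K = 7.50, k = 0.00870 s⁻¹)
    intermediate A → intermediate C (k = 5.20 × 10⁻⁴ s⁻¹)
    intermediate B → side product (k = 0.00950 s⁻¹)
    intermediate C ⇌ intermediate D (K = 0.560, k = 0.00560 s⁻¹)
    target ⇌ isomer of the product (K = 0.630, k = 0.0260 s⁻¹)
    solid reagent ⇌ partner, rate k8*(cs8 - [partner]) while solid is left; crystals form when [partner] > cs8 (solubility = 0.110 M, k = 0.00600 s⁻¹)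
    2 partner → self-condensation product (k = 0.0350 L mol⁻¹ s⁻¹)

In the flask, side product stood at 74.7 % after 25.0 min and at 74.7 % after 500 min. The split times its 74.7 % gives 12.2 % of target, and the flask held 12.5 %. The neighbouring flask, with 0.10 M of substrate, ended at a ratio of 0.192. The split times its 72.5 % of side product gives 11.8 % of target, and that flask held 13.9 %.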